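**Retrosynthetic overview**
1. Target ⇒ last, a Markovnikov radical hydration of an exocyclic methylene (sets the C‑7' carbinol), after C‑acylation of the enolised spiro trione with 3‑methylbutanoic acid.
2. Spiro trione ⇒ key step: gold‑catalysed 1,6‑enyne cyclisation ended by a semipinacol 1,2‑acyl shift. This expands a 4‑hydroxycyclopentane‑1,3‑dione to the six‑membered trione and creates the spiro centre while the cyclohexane ring closes.
3. Enyne carbinol ⇒ alkenyllithium (from a 2‑bromoallyl cyclopentanol) plus the monoanion of 3,3‑diprenylcyclopentane‑1,2,4‑trione.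
4. Cyclopentanol ⇒ cyclopent‑2‑en‑1‑one (asymmetric conjugate alkynylation with enolate allylation, then MeMgBr); trione ⇒ pentane‑2,4‑dione, prenyl bromide and dimethyl oxalate.
5. Ring order: diprenylcyclopentanetrione ring (later expanded) → cyclopentane ring (from cyclopentenone) → cyclohexane ring and six‑membered trione ring together in the key step.

Assumption: β‑dicarbonyl compounds are written as one tautomer each, and the target is the stereoisomer encoded by the given SMILES (spiro centre S in that tautomer).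

**Route**

Step 1
Reactants: 1 pentane‑2,4‑dione; 2 1‑bromo‑3‑methylbut‑2‑ene (prenyl bromide, 2.3 equiv)
Product: 3 3,3‑bis(3‑methylbut‑2‑en‑1‑yl)pentane‑2,4‑dione
Conditions: K2CO3 (3 equiv), acetone, 56 °C
Reagents that add atoms: none
Why: twofold C‑alkylation of the β‑diketonate by SN2 attack on the primary allylic carbon of the prenyl halide; no stereocentre is formed.

Step 2
Reactants: 3 3,3‑bis(3‑methylbut‑2‑en‑1‑yl)pentane‑2,4‑dione; 4 dimethyl oxalate
Product: 7 3,3‑bis(3‑methylbut‑2‑en‑1‑yl)cyclopentane‑1,2,4‑trione, via methyl ketone 5 (not isolated), via diketo ester 6 (not isolated)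
Conditions: NaOMe (3.2 equiv), MeOH, 0 °C; then 4, MeOH/toluene, 65 °C; aq. HCl
Reagents that add atoms: none
Why: retro‑Claisen deacetylation of the non‑enolisable β‑diketone gives ketone 5, whose CH3 and tertiary α‑CH then condense with the two ester groups of the oxalate (twofold Claisen condensation, driven by formation of the acidic enolised trione); no stereocentre is formed.

Step 3
Reactants: 8 cyclopent‑2‑en‑1‑one; 9 ethynyl(trimethyl)silane; 10 2,3‑dibromoprop‑1‑ene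
Product: 13 (2R,3S)‑2‑(2‑bromoprop‑2‑en‑1‑yl)‑3‑[(trimethylsilyl)ethynyl]cyclopentan‑1‑one, via alkynylalane 11 (not isolated), via aluminium enolate 12 (not isolated)
Conditions: 9, Me3Al, Et3N (10 mol %), heptane, 60 °C; then 8, Ni(acac)2 (5 mol %), t‑Bu‑cyano‑bis(oxazoline) ligand (6 mol %, the antipode that gives the 3S ketone), t‑BuOMe, 0 °C; then MeLi, THF, −78 °C; then 10, DMPU, −78 → −20 °C
Reagents that add atoms: none
Why: nickel‑catalysed enantioselective conjugate addition of the alkynylalane (an asymmetric Hooz–Schwartz‑type alkynylation) sets C‑3 (S) under ligand control, and the regiodefined enolate, activated as its lithium aluminate, is allylated (SN2) on the face opposite the alkynyl group to give the trans ketone (C‑2 R, also the thermodynamic isomer).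

Step 4
Reactants: 13 (2R,3S)‑2‑(2‑bromoprop‑2‑en‑1‑yl)‑3‑[(trimethylsilyl)ethynyl]cyclopentan‑1‑one
Product: 14 (1S,2R,3S)‑2‑(2‑bromoprop‑2‑en‑1‑yl)‑1‑methyl‑3‑[(trimethylsilyl)ethynyl]cyclopentan‑1‑ol
Conditions: MeMgBr, CeCl3, THF, −78 °C
Reagents that add atoms: methylmagnesium bromide, C[Mg]Br
Why: Grignard 1,2‑addition (cerium‑modified to suppress enolisation) in which methyl attacks the carbonyl face anti to the neighbouring C‑2 side chain (the slim alkynyl group on C‑3 does not shield that face), giving the tertiary alcohol with OH cis to the bromoallyl group (C‑1 S).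

Step 5
Reactants: 14 (1S,2R,3S)‑2‑(2‑bromoprop‑2‑en‑1‑yl)‑1‑methyl‑3‑[(trimethylsilyl)ethynyl]cyclopentan‑1‑ol; 7 3,3‑bis(3‑methylbut‑2‑en‑1‑yl)cyclopentane‑1,2,4‑trione
Product: 18 4‑hydroxy‑4‑{3‑[(1R,2S,5S)‑5‑ethynyl‑2‑hydroxy‑2‑methylcyclopentyl]prop‑1‑en‑2‑yl}‑5,5‑bis(3‑methylbut‑2‑en‑1‑yl)cyclopentane‑1,3‑dione (both C‑4 epimers), via dilithio alkoxide 15 (not isolated), via sodium enolate 16 (not isolated), via silylated adduct 17 (not isolated)
Conditions: 14, t‑BuLi (3.1 equiv), Et2O, −78 °C; 7, NaH (1.05 equiv), THF, 0 °C; combine, −78 → −30 °C; aq. HCl to pH 4; then AgNO3 (10 mol %), acetone/MeOH/H2O, rt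
Reagents that add atoms: none
Why: bromine–lithium exchange gives the alkenyllithium, which adds 1,2 to the only carbonyl of 16 that is not part of the enolate (C‑2 of the trione, next to the diprenyl carbon), so the carbinol carbon sits beside the quaternary carbon; the new carbinol centre forms as a mixture that converges in step 6, and silver‑catalysed protodesilylation frees the alkyne.

Step 6
Reactants: 18 4‑hydroxy‑4‑{3‑[(1R,2S,5S)‑5‑ethynyl‑2‑hydroxy‑2‑methylcyclopentyl]prop‑1‑en‑2‑yl}‑5,5‑bis(3‑methylbut‑2‑en‑1‑yl)cyclopentane‑1,3‑dione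
Product: 19 (1R,3'S,3a'R,7a'S)‑3',4‑dihydroxy‑3'‑methyl‑7'‑methylidene‑5,5‑bis(3‑methylbut‑2‑en‑1‑yl)octahydrospiro[cyclohexane‑1,5'‑inden]‑3‑ene‑2,6‑dione (trans ring fusion; C‑6 carbonyl axial, C‑2 carbonyl equatorial on the new cyclohexane)
Conditions: (Ph3P)AuNTf2 (5 mol %), dry CH2Cl2, 0 °C → rt
Reagents that add atoms: none
Why: Proposed new method: cationic monovalent gold activates the terminal alkyne, the 1,1‑disubstituted alkene attacks it through its CH2 terminus in a chair‑like transition state (trans fusion dictated by the cyclopentane), and the developing tertiary cation is quenched by a 1,2‑shift of the enolised acyl carbon C‑3 of the hydroxy‑dione (semipinacol), which expands the five‑membered dione to the six‑membered trione; the shift occurs anti to the new C–C bond, so the migrating carbon ends equatorial and the former carbinol carbon (the carbonyl next to the diprenyl carbon) ends axial, which is the required spiro configuration from either carbinol epimer, and protodeauration leaves the exocyclic methylene; the closest known reactions are gold‑catalysed enyne cycloisomerisation–semipinacol ring expansions of alkenyl cyclopropanols and cyclobutanols and Prins–pinacol annulations, none shown with an unstrained ring and a migrating acyl group.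

Step 7
Reactants: 19 (1R,3'S,3a'R,7a'S)‑3',4‑dihydroxy‑3'‑methyl‑7'‑methylidene‑5,5‑bis(3‑methylbut‑2‑en‑1‑yl)octahydrospiro[cyclohexane‑1,5'‑inden]‑3‑ene‑2,6‑dione; 20 3‑methylbutanoic acid
Product: 22 (1S,3'S,3a'R,7a'S)‑3',4‑dihydroxy‑3'‑methyl‑7'‑methylidene‑3‑(3‑methylbutanoyl)‑5,5‑bis(3‑methylbut‑2‑en‑1‑yl)octahydrospiro[cyclohexane‑1,5'‑inden]‑3‑ene‑2,6‑dione, via enol ester 21 (not isolated)
Conditions: DCC (1.2 equiv), DMAP (0.3 equiv), CH2Cl2, rt → 40 °C
Reagents that add atoms: none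
Why: Steglich‑type O‑acylation of the enol followed by DMAP‑mediated O‑to‑C acyl migration (Fries‑type rearrangement, standard for 2‑acylcyclohexane‑1,3‑diones) places the acyl group on the only enolic CH carbon; the tertiary alcohol is not acylated, no stereocentre is formed, and the spatial arrangement is unchanged (the spiro descriptor changes from R to S only through ligand priorities).

Step 8
Reactants: 22 (1S,3'S,3a'R,7a'S)‑3',4‑dihydroxy‑3'‑methyl‑7'‑methylidene‑3‑(3‑methylbutanoyl)‑5,5‑bis(3‑methylbut‑2‑en‑1‑yl)octahydrospiro[cyclohexane‑1,5'‑inden]‑3‑ene‑2,6‑dione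
Product: 24 (1S,3'S,3a'R,7'S,7a'S)‑3',4,7'‑trihydroxy‑3',7'‑dimethyl‑3‑(3‑methylbutanoyl)‑5,5‑bis(3‑methylbut‑2‑en‑1‑yl)octahydrospiro[cyclohexane‑1,5'‑inden]‑3‑ene‑2,6‑dione (CNP0198642.1), via hydroperoxide 23 (not isolated)
Conditions: Co(acac)2 (20 mol %), PhSiH3 (2 equiv), O2 (1 atm), i‑PrOH/CH2Cl2, 0 °C, stopped at full conversion of the methylene; then PPh3
Reagents that add atoms: dioxygen, O=O
Why: Mukaiyama hydration (metal‑hydride hydrogen atom transfer, O2 trapping, reduction) in which H adds to the unhindered exocyclic CH2, expected to react faster than the trisubstituted prenyl alkenes, and O2 takes the tertiary radical from the equatorial face because the axial face is covered by the axial C‑6 carbonyl, giving the 7'S alcohol (OH equatorial, CH3 axial).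

**Compound list**
1 | pentane‑2,4‑dione | CC(=O)CC(C)=O | starting material
2 | 1‑bromo‑3‑methylbut‑2‑ene | CC(C)=CCBr | starting material
3 | 3,3‑bis(3‑methylbut‑2‑en‑1‑yl)pentane‑2,4‑dione | CC(=O)C(CC=C(C)C)(CC=C(C)C)C(C)=O | intermediate
4 | dimethyl oxalate | COC(=O)C(=O)OC | starting material
5 | 6‑methyl‑3‑(3‑methylbut‑2‑en‑1‑yl)hept‑5‑en‑2‑one | CC(=O)C(CC=C(C)C)CC=C(C)C | intermediate
6 | methyl 8‑methyl‑5‑(3‑methylbut‑2‑en‑1‑yl)‑2,4‑dioxonon‑7‑enoate | COC(=O)C(=O)CC(=O)C(CC=C(C)C)CC=C(C)C | intermediate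
7 | 3,3‑bis(3‑methylbut‑2‑en‑1‑yl)cyclopentane‑1,2,4‑trione | O=C1CC(=O)C(CC=C(C)C)(CC=C(C)C)C1=O | intermediate
8 | cyclopent‑2‑en‑1‑one | O=C1C=CCC1 | starting material
9 | ethynyl(trimethyl)silane | C#C[Si](C)(C)C | starting material
10 | 2,3‑dibromoprop‑1‑ene | C=C(Br)CBr | starting material
11 | dimethyl[(trimethylsilyl)ethynyl]aluminium | C[Al](C)C#C[Si](C)(C)C | intermediate
12 | dimethylaluminium (3S)‑3‑[(trimethylsilyl)ethynyl]cyclopent‑1‑en‑1‑olate | C[Al](C)OC1=C[C@H](CC1)C#C[Si](C)(C)C | intermediate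
13 | (2R,3S)‑2‑(2‑bromoprop‑2‑en‑1‑yl)‑3‑[(trimethylsilyl)ethynyl]cyclopentan‑1‑one | C=C(Br)C[C@@H]1[C@H](CCC1=O)C#C[Si](C)(C)C | intermediate
14 | (1S,2R,3S)‑2‑(2‑bromoprop‑2‑en‑1‑yl)‑1‑methyl‑3‑[(trimethylsilyl)ethynyl]cyclopentan‑1‑ol | C=C(Br)C[C@@H]1[C@H](CC[C@]1(C)O)C#C[Si](C)(C)C | intermediate
15 | lithium (1S,2R,3S)‑2‑(2‑lithioprop‑2‑en‑1‑yl)‑1‑methyl‑3‑[(trimethylsilyl)ethynyl]cyclopentan‑1‑olate | [Li]C(=C)C[C@@H]1[C@H](CC[C@]1(C)O[Li])C#C[Si](C)(C)C | intermediate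
16 | sodium 3,5‑dioxo‑4,4‑bis(3‑methylbut‑2‑en‑1‑yl)cyclopent‑1‑en‑1‑olate | [Na+].[O-]C1=CC(=O)C(CC=C(C)C)(CC=C(C)C)C1=O | intermediate
17 | 4‑hydroxy‑4‑{3‑[(1R,2S,5S)‑2‑hydroxy‑2‑methyl‑5‑[(trimethylsilyl)ethynyl]cyclopentyl]prop‑1‑en‑2‑yl}‑5,5‑bis(3‑methylbut‑2‑en‑1‑yl)cyclopentane‑1,3‑dione (both C‑4 epimers) | C=C(C[C@@H]1[C@H](CC[C@]1(C)O)C#C[Si](C)(C)C)C2(O)C(=O)CC(=O)C2(CC=C(C)C)CC=C(C)C | intermediate
18 | 4‑hydroxy‑4‑{3‑[(1R,2S,5S)‑5‑ethynyl‑2‑hydroxy‑2‑methylcyclopentyl]prop‑1‑en‑2‑yl}‑5,5‑bis(3‑methylbut‑2‑en‑1‑yl)cyclopentane‑1,3‑dione (both C‑4 epimers) | C=C(C[C@@H]1[C@H](CC[C@]1(C)O)C#C)C2(O)C(=O)CC(=O)C2(CC=C(C)C)CC=C(C)C | intermediate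
19 | (1R,3'S,3a'R,7a'S)‑3',4‑dihydroxy‑3'‑methyl‑7'‑methylidene‑5,5‑bis(3‑methylbut‑2‑en‑1‑yl)octahydrospiro[cyclohexane‑1,5'‑inden]‑3‑ene‑2,6‑dione | CC(C)=CCC1(CC=C(C)C)C(=O)[C@@]2(C[C@@H]3[C@H](CC[C@]3(C)O)C(=C)C2)C(=O)C=C1O | intermediate
20 | 3‑methylbutanoic acid | CC(C)CC(O)=O | starting material
21 | (1R,3'S,3a'R,7a'S)‑3'‑hydroxy‑3'‑methyl‑7'‑methylidene‑5,5‑bis(3‑methylbut‑2‑en‑1‑yl)‑2,6‑dioxooctahydrospiro[cyclohexane‑1,5'‑inden]‑3‑en‑4‑yl 3‑methylbutanoate | CC(C)=CCC1(CC=C(C)C)C(=O)[C@@]2(C[C@@H]3[C@H](CC[C@]3(C)O)C(=C)C2)C(=O)C=C1OC(=O)CC(C)C | intermediate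
22 | (1S,3'S,3a'R,7a'S)‑3',4‑dihydroxy‑3'‑methyl‑7'‑methylidene‑3‑(3‑methylbutanoyl)‑5,5‑bis(3‑methylbut‑2‑en‑1‑yl)octahydrospiro[cyclohexane‑1,5'‑inden]‑3‑ene‑2,6‑dione | CC(C)=CCC1(CC=C(C)C)C(=O)[C@@]2(C[C@@H]3[C@H](CC[C@]3(C)O)C(=C)C2)C(=O)C(C(=O)CC(C)C)=C1O | intermediate
23 | (1S,3'S,3a'R,7'S,7a'S)‑7'‑hydroperoxy‑3',4‑dihydroxy‑3',7'‑dimethyl‑3‑(3‑methylbutanoyl)‑5,5‑bis(3‑methylbut‑2‑en‑1‑yl)octahydrospiro[cyclohexane‑1,5'‑inden]‑3‑ene‑2,6‑dione | CC(C)=CCC1(CC=C(C)C)C(=O)[C@@]2(C[C@@H]3[C@H](CC[C@]3(C)O)[C@@](C)(OO)C2)C(=O)C(C(=O)CC(C)C)=C1O | intermediate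
24 | (1S,3'S,3a'R,7'S,7a'S)‑3',4,7'‑trihydroxy‑3',7'‑dimethyl‑3‑(3‑methylbutanoyl)‑5,5‑bis(3‑methylbut‑2‑en‑1‑yl)octahydrospiro[cyclohexane‑1,5'‑inden]‑3‑ene‑2,6‑dione | CC(C)=CCC1(CC=C(C)C)C(=O)[C@@]2(C[C@@H]3[C@H](CC[C@]3(C)O)[C@@](C)(O)C2)C(=O)C(C(=O)CC(C)C)=C1O | target

**Step count and risks**

Total steps: 8. Longest linear sequence: 6 (steps 3 to 8 from cyclopent‑2‑en‑1‑one, or steps 1, 2, 5 to 8 from pentane‑2,4‑dione).

Most likely to fail:

Step 6 (the proposed new step). The acyl shift may be too slow to end the cyclisation, or the diprenyl carbon may migrate instead. The fallback uses known chemistry, sets out from 18 and comes back at 19. The gold‑catalysed cyclisation is run as a hydroxycyclisation of the 1,6‑enyne [(Ph3P)AuNTf2, wet dioxane], so that water captures the tertiary cation and gives 4‑hydroxy‑4‑[(3S,3aR,5S,7aS)‑3,5‑dihydroxy‑3‑methyl‑7‑methylideneoctahydro‑1H‑inden‑5‑yl]‑5,5‑bis(3‑methylbut‑2‑en‑1‑yl)cyclopentane‑1,3‑dione F1. The pinacol rearrangement of this vicinal diol (1,2‑acyl shift) is then triggered with catalytic BF3·OEt2 in CH2Cl2 at −40 °C to reach 19. The spiro configuration is then decided at a free cation, so the two spiro epimers must be separated.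

Step 3. The enantioselectivity of the nickel alkynylation on cyclopentenone is uncertain, and the aluminium enolate may be slow to allylate. The fallback sets out from 9 and comes back at 13. Lithium (trimethylsilyl)acetylide F3 (from 9 and n‑BuLi) adds to the further starting material 3‑methoxycyclopent‑2‑en‑1‑one F2 to give 3‑methoxy‑1‑[(trimethylsilyl)ethynyl]cyclopent‑2‑en‑1‑ol F4. Aqueous acid (Stork–Danheiser transposition) turns it into 3‑[(trimethylsilyl)ethynyl]cyclopent‑2‑en‑1‑one F5. Copper hydride asymmetric conjugate reduction [Cu(OAc)2, DTBM‑SEGPHOS in the antipode that gives 3S, PhMe2SiH, toluene] delivers {[(3S)‑3‑[(trimethylsilyl)ethynyl]cyclopent‑1‑en‑1‑yl]oxy}dimethyl(phenyl)silane F6. MeLi and then 10 convert this regiodefined silyl enol ether into 13.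

Step 8. The prenyl alkenes may be hydrated too, or the strained axial‑methyl product may form slowly. The fallback sets out from 22 and comes back at 24. It is a polar oxymercuration–demercuration, which is selective for the terminal 1,1‑disubstituted alkene: Hg(OAc)2 in THF/H2O gives (1S,3'S,3a'R,7'S,7a'S)‑7'‑[(acetoxymercurio)methyl]‑3',4,7'‑trihydroxy‑3'‑methyl‑3‑(3‑methylbutanoyl)‑5,5‑bis(3‑methylbut‑2‑en‑1‑yl)octahydrospiro[cyclohexane‑1,5'‑inden]‑3‑ene‑2,6‑dione F7. NaBH4 in aqueous NaOH then replaces mercury by hydrogen. Participation of the axial carbonyl oxygen could give the C‑7' epimer here, which is why this is the fallback and not the main route.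

Further compounds
F1 | step 6 | 4‑hydroxy‑4‑[(3S,3aR,5S,7aS)‑3,5‑dihydroxy‑3‑methyl‑7‑methylideneoctahydro‑1H‑inden‑5‑yl]‑5,5‑bis(3‑methylbut‑2‑en‑1‑yl)cyclopentane‑1,3‑dione | C=C1C[C@@](O)(C[C@@H]2[C@@H]1CC[C@]2(C)O)C3(O)C(=O)CC(=O)C3(CC=C(C)C)CC=C(C)C
F2 | step 3 | 3‑methoxycyclopent‑2‑en‑1‑one | COC1=CC(=O)CC1
F3 | step 3 | lithium (trimethylsilyl)acetylide | [Li]C#C[Si](C)(C)C
F4 | step 3 | 3‑methoxy‑1‑[(trimethylsilyl)ethynyl]cyclopent‑2‑en‑1‑ol | COC1=CC(O)(CC1)C#C[Si](C)(C)C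
F5 | step 3 | 3‑[(trimethylsilyl)ethynyl]cyclopent‑2‑en‑1‑one | O=C1C=C(CC1)C#C[Si](C)(C)C
F6 | step 3 | {[(3S)‑3‑[(trimethylsilyl)ethynyl]cyclopent‑1‑en‑1‑yl]oxy}dimethyl(phenyl)silane | C[Si](C)(c1ccccc1)OC1=C[C@H](CC1)C#C[Si](C)(C)C
F7 | step 8 | (1S,3'S,3a'R,7'S,7a'S)‑7'‑[(acetoxymercurio)methyl]‑3',4,7'‑trihydroxy‑3'‑methyl‑3‑(3‑methylbutanoyl)‑5,5‑bis(3‑methylbut‑2‑en‑1‑yl)octahydrospiro[cyclohexane‑1,5'‑inden]‑3‑ene‑2,6‑dione | CC(C)=CCC1(CC=C(C)C)C(=O)[C@@]2(C[C@@H]3[C@H](CC[C@]3(C)O)[C@@](C[Hg]OC(C)=O)(O)C2)C(=O)C(C(=O)CC(C)C)=C1O
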